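**Retrosynthetic overview**
1. The cyclohexene ring is made last, by a biomimetic exo Diels–Alder reaction between a dehydroprenyl flavanonol diene and a chromene 2'-hydroxychalcone under chiral borate control, followed by removal of the acetate and silyl groups.
2. Pyranone ring C of the flavanonol is cut at C3–C4. The C3-hydroxy/C4-keto acyloin, with C4 on ring A ortho to O1, is a benzoin retron and leads back to a racemic open-chain dialdehyde ether. There C2 (benzylic, bound to O1, alpha to the acceptor aldehyde) is configurationally labile, so one chiral carbene-catalysed benzoin closure with dynamic kinetic resolution sets C2 and C3.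
3. The dialdehyde comes from a Williamson ether of a 4-O-silyl salicylaldehyde with an alpha-bromo arylacetate, reduction, Suzuki coupling of the dienyl boronate and double oxidation.
4. The chalcone comes from chromenylation of 2,4-dihydroxyacetophenone, Claisen–Schmidt condensation and exchange of MOM for acetate groups.
5. Order of ring formation: chromene ring, then pyranone ring C (key step), then the cyclohexene.

Key step: step 10

Remark on the chemistry: the sense of induction of the triazolium salt (step 10) and of VANOL (step 17) is assigned from the usual models for these catalyst classes. The antipode written is the one expected to give the stated configuration; its mirror image is to be used if a first run shows the opposite sense.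

**Route**

Step 1
Reactants: 1 2,4-dihydroxybenzaldehyde
Product: 2 2-hydroxy-4-[(triisopropylsilyl)oxy]benzaldehyde
Conditions: TIPSCl (1.05 equiv), imidazole, CH2Cl2, 0 °C
Reagents that add atoms: triisopropylsilyl chloride, CC(C)[Si](Cl)(C(C)C)C(C)C
Why: Selective silyl ether formation at the 4-OH, which is more acidic and unhindered, while the 2-OH is held in a hydrogen bond to the aldehyde.

Step 2
Reactants: 3 methyl 2-(2-hydroxyphenyl)acetate
Product: 4 methyl 2-(5-bromo-2-hydroxyphenyl)acetate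
Conditions: NBS (1.0 equiv), MeCN, 0 °C to rt
Reagents that add atoms: N-bromosuccinimide, O=C1CCC(=O)N1Br
Why: Electrophilic aromatic bromination should go para to the phenol OH, the position that later carries the diene.

Step 3
Reactants: 4 methyl 2-(5-bromo-2-hydroxyphenyl)acetate
Product: 5 methyl 2-{5-bromo-2-[(triisopropylsilyl)oxy]phenyl}acetate
Conditions: TIPSCl, imidazole, DMF, rt
Reagents that add atoms: triisopropylsilyl chloride, CC(C)[Si](Cl)(C(C)C)C(C)C
Why: Standard silyl ether formation; TIPS is chosen to survive carbonate, hydride, aqueous phosphate and carbene/amine conditions.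

Step 4
Reactants: 5 methyl 2-{5-bromo-2-[(triisopropylsilyl)oxy]phenyl}acetate
Product: 6 methyl 2-bromo-2-{5-bromo-2-[(triisopropylsilyl)oxy]phenyl}acetate (racemic)
Conditions: NBS, AIBN (cat.), PhCF3, 80 °C
Reagents that add atoms: N-bromosuccinimide, O=C1CCC(=O)N1Br
Why: Wohl–Ziegler radical bromination at the benzylic, ester-activated C–H; a racemic bromide is sufficient.

Step 5
Reactants: 2 2-hydroxy-4-[(triisopropylsilyl)oxy]benzaldehyde; 6 methyl 2-bromo-2-{5-bromo-2-[(triisopropylsilyl)oxy]phenyl}acetate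
Product: 7 methyl 2-{5-bromo-2-[(triisopropylsilyl)oxy]phenyl}-2-{2-formyl-5-[(triisopropylsilyl)oxy]phenoxy}acetate (racemic)
Conditions: K2CO3, acetone, rt
Reagents that add atoms: none
Why: Williamson ether synthesis (SN2 of the salicylaldehyde phenoxide on the activated benzylic alpha-bromo ester); the new centre is left racemic on purpose because it is equilibrated in step 10.

Step 6
Reactants: 7 methyl 2-{5-bromo-2-[(triisopropylsilyl)oxy]phenyl}-2-{2-formyl-5-[(triisopropylsilyl)oxy]phenoxy}acetate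
Product: 8 2-{5-bromo-2-[(triisopropylsilyl)oxy]phenyl}-2-{2-(hydroxymethyl)-5-[(triisopropylsilyl)oxy]phenoxy}ethan-1-ol (racemic)
Conditions: DIBAL-H (excess), CH2Cl2, −78 to 0 °C; aq. Rochelle salt
Reagents that add atoms: none
Why: Hydride reduction of ester and aryl aldehyde to the diol removes every base-sensitive carbonyl before the cross-coupling; aryl bromide and aryl silyl ethers are inert.

Step 7
Reactants: 9 2-methylbut-1-en-3-yne
Product: 10 (E)-4,4,5,5-tetramethyl-2-(3-methylbuta-1,3-dien-1-yl)-1,3,2-dioxaborolane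
Conditions: pinacolborane, Cp2Zr(H)Cl (5 mol %), Et3N (10 mol %), neat, 60 °C
Reagents that add atoms: pinacolborane, CC1(C)OBOC1(C)C
Why: Zirconium-catalysed hydroboration of the terminal alkyne is syn and anti-Markovnikov, which gives the E-dienyl boronate and leaves the isopropenyl group untouched.

Step 8
Reactants: 8 2-{5-bromo-2-[(triisopropylsilyl)oxy]phenyl}-2-{2-(hydroxymethyl)-5-[(triisopropylsilyl)oxy]phenoxy}ethan-1-ol; 10 (E)-4,4,5,5-tetramethyl-2-(3-methylbuta-1,3-dien-1-yl)-1,3,2-dioxaborolane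
Product: 11 2-{2-(hydroxymethyl)-5-[(triisopropylsilyl)oxy]phenoxy}-2-{5-[(1E)-3-methylbuta-1,3-dien-1-yl]-2-[(triisopropylsilyl)oxy]phenyl}ethan-1-ol (racemic)
Conditions: Pd(dppf)Cl2 (5 mol %), K3PO4, THF/H2O, 60 °C
Reagents that add atoms: none
Why: Suzuki–Miyaura coupling with retention of the E alkene geometry; the diol tolerates the aqueous base.

Step 9
Reactants: 11 2-{2-(hydroxymethyl)-5-[(triisopropylsilyl)oxy]phenoxy}-2-{5-[(1E)-3-methylbuta-1,3-dien-1-yl]-2-[(triisopropylsilyl)oxy]phenyl}ethan-1-ol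
Product: 12 2-(1-{5-[(1E)-3-methylbuta-1,3-dien-1-yl]-2-[(triisopropylsilyl)oxy]phenyl}-2-oxoethoxy)-4-[(triisopropylsilyl)oxy]benzaldehyde (racemic)
Conditions: Dess–Martin periodinane, NaHCO3, CH2Cl2, 0 °C to rt; filtered and used at once
Reagents that add atoms: none
Why: Buffered Dess–Martin oxidation should convert the benzylic and the primary alcohol to the two aldehydes without touching the diene.

Step 10
Reactants: 12 2-(1-{5-[(1E)-3-methylbuta-1,3-dien-1-yl]-2-[(triisopropylsilyl)oxy]phenyl}-2-oxoethoxy)-4-[(triisopropylsilyl)oxy]benzaldehyde (racemic)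
Product: 14 (2R,3R)-3-hydroxy-2-{5-[(1E)-3-methylbuta-1,3-dien-1-yl]-2-[(triisopropylsilyl)oxy]phenyl}-7-[(triisopropylsilyl)oxy]-2,3-dihydro-4H-chromen-4-one, via (R)-dialdehyde 13 (not isolated)
Conditions: (5aR,10bS)-2-(pentafluorophenyl)-5a,10b-dihydro-4H,6H-indeno[2,1-b][1,2,4]triazolo[4,3-d][1,4]oxazin-2-ium tetrafluoroborate (15 mol %), i-Pr2NEt (30 mol %), toluene (0.02 M), 4 Å MS, rt
Reagents that add atoms: none
Why: Proposed new method: the triazolylidene freed by the amine adds to the aryl aldehyde and, after proton transfer, the Breslow intermediate (acyl-anion equivalent at the future C4) attacks the pendant aliphatic aldehyde carbon (future C3), after which proton transfer and loss of the carbene release the C3-hydroxy C4-ketone; the closest known reaction types are the triazolium-catalysed intramolecular crossed aldehyde–ketone benzoin that closes 3-hydroxychroman-4-ones from 2-(2-oxoalkoxy)benzaldehydes, and benzoin cyclisations run as dynamic kinetic resolutions on acceptors with a labile alpha centre. Ring C closes in a 6-exo-trig mode, the attacked C=O being exocyclic to the forming pyranone. C3 is set by the catalyst, whose aminoindane backbone blocks one face of the enaminol while the enaminol O–H hydrogen-bonds the acceptor carbonyl and so fixes which aldehyde face is attacked. C2 is set by dynamic kinetic resolution: its hydrogen is benzylic, alpha to oxygen and alpha to the acceptor aldehyde, so the enantiomers of 12 should interconvert through the enol under the amine, and only (R)-13 can pass through the chair-like transition state with the C2 aryl group equatorial and anti to the forming C3–O bond, which leads to the 2,3-trans (2R,3R) ketol. The step needs donor/acceptor chemoselectivity (the aryl aldehyde must be the acyl donor, otherwise the regioisomeric 4-hydroxychroman-3-one or beta-elimination of the aryloxide would result), and the benzoin closure must outrun the 5-exo aldol of the C2 enol onto the aryl aldehyde. The first is secured because the alpha-branched, alpha-oxygenated aliphatic aldehyde is too hindered to form a Breslow intermediate yet is strongly electrophilic, while o-alkoxybenzaldehydes are proven donors in this ring size; the second because the aldol must build a congested quaternary centre reversibly, whereas the aryl-conjugated ketol is a thermodynamic sink.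

Step 11
Reactants: 14 (2R,3R)-3-hydroxy-2-{5-[(1E)-3-methylbuta-1,3-dien-1-yl]-2-[(triisopropylsilyl)oxy]phenyl}-7-[(triisopropylsilyl)oxy]-2,3-dihydro-4H-chromen-4-one
Product: 15 (2R,3R)-2-{5-[(1E)-3-methylbuta-1,3-dien-1-yl]-2-[(triisopropylsilyl)oxy]phenyl}-3-[(triethylsilyl)oxy]-7-[(triisopropylsilyl)oxy]-2,3-dihydro-4H-chromen-4-one
Conditions: TESCl, imidazole, DMF, 0 °C
Reagents that add atoms: chlorotriethylsilane, CC[Si](Cl)(CC)CC
Why: Silyl ether formation with a weak base that should neither enolise nor ring-open the ketol; it masks the chelating alpha-ketol before the boron-mediated cycloaddition.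

Step 12
Reactants: 16 2,4-dihydroxyacetophenone; 17 3-methylbut-2-enal
Product: 18 1-(5-hydroxy-2,2-dimethyl-2H-chromen-6-yl)ethan-1-one
Conditions: pyridine, 120 °C, sealed tube
Reagents that add atoms: none
Why: Chromenylation by condensation of the enal at the ring carbon between the two oxygens and oxa-6π electrocyclisation through the free 4-OH; the chelated 2-OH stays free, which fixes the regiochemistry.

Step 13
Reactants: 1 2,4-dihydroxybenzaldehyde
Product: 19 2,4-bis(methoxymethoxy)benzaldehyde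
Conditions: MOMCl, K2CO3, acetone, reflux
Reagents that add atoms: chloromethyl methyl ether, COCCl
Why: O-alkylation of both phenols gives a base-stable aldehyde for the aldol condensation.

Step 14
Reactants: 18 1-(5-hydroxy-2,2-dimethyl-2H-chromen-6-yl)ethan-1-one; 19 2,4-bis(methoxymethoxy)benzaldehyde
Product: 20 (E)-3-[2,4-bis(methoxymethoxy)phenyl]-1-(5-hydroxy-2,2-dimethyl-2H-chromen-6-yl)prop-2-en-1-one
Conditions: KOH, EtOH/H2O, rt
Reagents that add atoms: none
Why: Claisen–Schmidt condensation (aldol addition, then E1cB dehydration) gives the E enone under thermodynamic control.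

Step 15
Reactants: 20 (E)-3-[2,4-bis(methoxymethoxy)phenyl]-1-(5-hydroxy-2,2-dimethyl-2H-chromen-6-yl)prop-2-en-1-one
Product: 21 (E)-3-(2,4-dihydroxyphenyl)-1-(5-hydroxy-2,2-dimethyl-2H-chromen-6-yl)prop-2-en-1-one
Conditions: 3 M HCl, MeOH, 50 °C, dark
Reagents that add atoms: none
Why: Acid-catalysed acetal exchange removes both MOM groups; chromene and E enone should survive dilute methanolic acid in the dark.

Step 16
Reactants: 21 (E)-3-(2,4-dihydroxyphenyl)-1-(5-hydroxy-2,2-dimethyl-2H-chromen-6-yl)prop-2-en-1-one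
Product: 22 4-[(1E)-3-(5-hydroxy-2,2-dimethyl-2H-chromen-6-yl)-3-oxoprop-1-en-1-yl]-1,3-phenylene diacetate
Conditions: Ac2O (2.2 equiv), pyridine, CH2Cl2, 0 °C
Reagents that add atoms: acetic anhydride, CC(=O)OC(C)=O
Why: Acetylation of the two free resorcinol hydroxyls; the 2'-OH is hydrogen-bonded to the ketone, reacts far more slowly and stays free for boron chelation.

Step 17
Reactants: 15 (2R,3R)-2-{5-[(1E)-3-methylbuta-1,3-dien-1-yl]-2-[(triisopropylsilyl)oxy]phenyl}-3-[(triethylsilyl)oxy]-7-[(triisopropylsilyl)oxy]-2,3-dihydro-4H-chromen-4-one; 22 4-[(1E)-3-(5-hydroxy-2,2-dimethyl-2H-chromen-6-yl)-3-oxoprop-1-en-1-yl]-1,3-phenylene diacetate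
Product: 23 exo (all-trans) cycloadduct 4-[(1S,5R,6R)-6-(5-hydroxy-2,2-dimethyl-2H-chromene-6-carbonyl)-3-methyl-5-{3-[(2R,3R)-4-oxo-3-[(triethylsilyl)oxy]-7-[(triisopropylsilyl)oxy]-3,4-dihydro-2H-chromen-2-yl]-4-[(triisopropylsilyl)oxy]phenyl}cyclohex-3-en-1-yl]-1,3-phenylene diacetate
Conditions: BH3·THF, AcOH, (S)-VANOL [(S)-3,3'-diphenyl-2,2'-binaphthalene-1,1'-diol] (1.2 equiv each), THF, rt; then 22; then 15, rt, dark
Reagents that add atoms: none
Why: Diels–Alder reaction in which the 2'-hydroxychalcone forms a chiral borate chelate that lowers the enone LUMO and shields one face, the diene CH2 terminus bonds to the enone beta carbon, the E dienophile geometry gives the C4/C5 trans relation, the exo transition state gives the C3/C4 trans relation (the endo isomer is expected beside it and should be separable), and the absolute configuration of the three new centres is ligand-controlled because the flavanonol centres are remote.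

Step 18
Reactants: 23 exo cycloadduct (diacetate, two TIPS ethers, one TES ether)
Product: 24 (2R,3R)-2-{5-[(1R,5S,6R)-5-(2,4-dihydroxyphenyl)-6-(5-hydroxy-2,2-dimethyl-2H-chromene-6-carbonyl)-3-methylcyclohex-2-en-1-yl]-2-[(triisopropylsilyl)oxy]phenyl}-3-[(triethylsilyl)oxy]-7-[(triisopropylsilyl)oxy]-2,3-dihydro-4H-chromen-4-one
Conditions: NH4OAc (10 equiv), MeOH/THF/H2O, rt
Reagents that add atoms: none
Why: Ammonium acetate-promoted methanolysis cleaves phenolic acetates near neutral pH, which avoids base that could ring-open or epimerise the flavanonol; the silyl ethers should remain.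

Step 19
Reactants: 24 bis-TIPS/TES-protected adduct
Product: 25 (2R,3R)-2-{5-[(1R,5S,6R)-5-(2,4-dihydroxyphenyl)-6-(5-hydroxy-2,2-dimethyl-2H-chromene-6-carbonyl)-3-methylcyclohex-2-en-1-yl]-2-hydroxyphenyl}-3,7-dihydroxy-2,3-dihydro-4H-chromen-4-one (CNP0204112.1)
Conditions: TBAF, AcOH (1:1), THF, 0 °C to rt
Reagents that add atoms: none
Why: Fluoride cleaves the two aryl TIPS ethers and the TES ether, and acetic acid buffers the liberated phenoxides so that C2/C3 of the flavanonol and the ketone alpha centre of the cyclohexene are not epimerised.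

**Compound list**
1 | 2,4-dihydroxybenzaldehyde | O=Cc1ccc(O)cc1O | starting material
2 | 2-hydroxy-4-[(triisopropylsilyl)oxy]benzaldehyde | O=Cc1ccc(O[Si](C(C)C)(C(C)C)C(C)C)cc1O | intermediate
3 | methyl 2-(2-hydroxyphenyl)acetate | COC(=O)Cc1ccccc1O | starting material
4 | methyl 2-(5-bromo-2-hydroxyphenyl)acetate | COC(=O)Cc1cc(Br)ccc1O | intermediate
5 | methyl 2-{5-bromo-2-[(triisopropylsilyl)oxy]phenyl}acetate | COC(=O)Cc1cc(Br)ccc1O[Si](C(C)C)(C(C)C)C(C)C | intermediate
6 | methyl 2-bromo-2-{5-bromo-2-[(triisopropylsilyl)oxy]phenyl}acetate (racemic) | COC(=O)C(Br)c1cc(Br)ccc1O[Si](C(C)C)(C(C)C)C(C)C | intermediate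
7 | methyl 2-{5-bromo-2-[(triisopropylsilyl)oxy]phenyl}-2-{2-formyl-5-[(triisopropylsilyl)oxy]phenoxy}acetate (racemic) | COC(=O)C(Oc1cc(O[Si](C(C)C)(C(C)C)C(C)C)ccc1C=O)c1cc(Br)ccc1O[Si](C(C)C)(C(C)C)C(C)C | intermediate
8 | 2-{5-bromo-2-[(triisopropylsilyl)oxy]phenyl}-2-{2-(hydroxymethyl)-5-[(triisopropylsilyl)oxy]phenoxy}ethan-1-ol (racemic) | OCC(Oc1cc(O[Si](C(C)C)(C(C)C)C(C)C)ccc1CO)c1cc(Br)ccc1O[Si](C(C)C)(C(C)C)C(C)C | intermediate
9 | 2-methylbut-1-en-3-yne | C=C(C)C#C | starting material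
10 | (E)-4,4,5,5-tetramethyl-2-(3-methylbuta-1,3-dien-1-yl)-1,3,2-dioxaborolane | CC(=C)/C=C/B1OC(C)(C)C(C)(C)O1 | intermediate
11 | 2-{2-(hydroxymethyl)-5-[(triisopropylsilyl)oxy]phenoxy}-2-{5-[(1E)-3-methylbuta-1,3-dien-1-yl]-2-[(triisopropylsilyl)oxy]phenyl}ethan-1-ol (racemic) | CC(=C)/C=C/c1ccc(O[Si](C(C)C)(C(C)C)C(C)C)c(C(CO)Oc2cc(O[Si](C(C)C)(C(C)C)C(C)C)ccc2CO)c1 | intermediate
12 | 2-(1-{5-[(1E)-3-methylbuta-1,3-dien-1-yl]-2-[(triisopropylsilyl)oxy]phenyl}-2-oxoethoxy)-4-[(triisopropylsilyl)oxy]benzaldehyde (racemic) | CC(=C)/C=C/c1ccc(O[Si](C(C)C)(C(C)C)C(C)C)c(C(C=O)Oc2cc(O[Si](C(C)C)(C(C)C)C(C)C)ccc2C=O)c1 | intermediate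
13 | (R)-enantiomer of dialdehyde 12 | CC(=C)/C=C/c1ccc(O[Si](C(C)C)(C(C)C)C(C)C)c([C@H](C=O)Oc2cc(O[Si](C(C)C)(C(C)C)C(C)C)ccc2C=O)c1 | intermediate
14 | (2R,3R)-3-hydroxy-2-{5-[(1E)-3-methylbuta-1,3-dien-1-yl]-2-[(triisopropylsilyl)oxy]phenyl}-7-[(triisopropylsilyl)oxy]-2,3-dihydro-4H-chromen-4-one | CC(=C)/C=C/c1ccc(O[Si](C(C)C)(C(C)C)C(C)C)c([C@H]2Oc3cc(O[Si](C(C)C)(C(C)C)C(C)C)ccc3C(=O)[C@@H]2O)c1 | intermediate
15 | (2R,3R)-2-{5-[(1E)-3-methylbuta-1,3-dien-1-yl]-2-[(triisopropylsilyl)oxy]phenyl}-3-[(triethylsilyl)oxy]-7-[(triisopropylsilyl)oxy]-2,3-dihydro-4H-chromen-4-one | CC(=C)/C=C/c1ccc(O[Si](C(C)C)(C(C)C)C(C)C)c([C@H]2Oc3cc(O[Si](C(C)C)(C(C)C)C(C)C)ccc3C(=O)[C@@H]2O[Si](CC)(CC)CC)c1 | intermediate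
16 | 2,4-dihydroxyacetophenone | CC(=O)c1ccc(O)cc1O | starting material
17 | 3-methylbut-2-enal | CC(C)=CC=O | starting material
18 | 1-(5-hydroxy-2,2-dimethyl-2H-chromen-6-yl)ethan-1-one | CC(=O)c1ccc2OC(C)(C)C=Cc2c1O | intermediate
19 | 2,4-bis(methoxymethoxy)benzaldehyde | COCOc1ccc(C=O)c(OCOC)c1 | intermediate
20 | (E)-3-[2,4-bis(methoxymethoxy)phenyl]-1-(5-hydroxy-2,2-dimethyl-2H-chromen-6-yl)prop-2-en-1-one | COCOc1ccc(/C=C/C(=O)c2ccc3OC(C)(C)C=Cc3c2O)c(OCOC)c1 | intermediate
21 | (E)-3-(2,4-dihydroxyphenyl)-1-(5-hydroxy-2,2-dimethyl-2H-chromen-6-yl)prop-2-en-1-one | Oc1ccc(/C=C/C(=O)c2ccc3OC(C)(C)C=Cc3c2O)c(O)c1 | intermediate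
22 | 4-[(1E)-3-(5-hydroxy-2,2-dimethyl-2H-chromen-6-yl)-3-oxoprop-1-en-1-yl]-1,3-phenylene diacetate | CC(=O)Oc1ccc(/C=C/C(=O)c2ccc3OC(C)(C)C=Cc3c2O)c(OC(C)=O)c1 | intermediate
23 | exo (all-trans) cycloadduct; diacetate, two TIPS ethers, one TES ether; cyclohexene centres as in the target, flavanonol 2R,3R | CC1=C[C@@H](c2ccc(O[Si](C(C)C)(C(C)C)C(C)C)c([C@H]3Oc4cc(O[Si](C(C)C)(C(C)C)C(C)C)ccc4C(=O)[C@@H]3O[Si](CC)(CC)CC)c2)[C@H](C(=O)c2ccc3c(c2O)C=CC(C)(C)O3)[C@@H](c2ccc(OC(C)=O)cc2OC(C)=O)C1 | intermediate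
24 | deacetylated cycloadduct; two TIPS ethers, one TES ether | CC1=C[C@@H](c2ccc(O[Si](C(C)C)(C(C)C)C(C)C)c([C@H]3Oc4cc(O[Si](C(C)C)(C(C)C)C(C)C)ccc4C(=O)[C@@H]3O[Si](CC)(CC)CC)c2)[C@H](C(=O)c2ccc3c(c2O)C=CC(C)(C)O3)[C@@H](c2ccc(O)cc2O)C1 | intermediate
25 | CNP0204112.1, (2R,3R)-2-{5-[(1R,5S,6R)-5-(2,4-dihydroxyphenyl)-6-(5-hydroxy-2,2-dimethyl-2H-chromene-6-carbonyl)-3-methylcyclohex-2-en-1-yl]-2-hydroxyphenyl}-3,7-dihydroxy-2,3-dihydro-4H-chromen-4-one | CC1=C[C@@H](c2ccc(O)c([C@H]3Oc4cc(O)ccc4C(=O)[C@@H]3O)c2)[C@H](C(=O)c2ccc3c(c2O)C=CC(C)(C)O3)[C@@H](c2ccc(O)cc2O)C1 | target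

**Step count and risks**
Total step count: 19. Longest linear sequence: 12 steps (steps 2, 3, 4, 5, 6, 8, 9, 10, 11, 17, 18, 19, from compound 3).

Steps most likely to fail:

1. Step 10 (Proposed new method). What may go wrong: the carbene may engage the aliphatic aldehyde (wrong ketol regiochemistry or expulsion of the aryloxide), the C2 enol may close by aldol reaction, or racemisation may be too slow for the dynamic resolution, leaving poor stereocontrol. The fallback uses known chemistry and still closes ring C at C3–C4, by olefin metathesis; it sets out from compound 2 and commercial 5-bromo-2-hydroxybenzaldehyde and comes back at compound 14. The bromo aldehyde is silylated (TIPSCl, imidazole) to 5-bromo-2-[(triisopropylsilyl)oxy]benzaldehyde F1, extended by Horner–Wadsworth–Emmons olefination (triethyl phosphonoacetate, NaH) to the E cinnamate F2, reduced (DIBAL-H) to the cinnamyl alcohol F3 and converted (ClCO2Me, pyridine) to the methyl carbonate F4. Iridium-catalysed asymmetric allylic etherification of phenol 2 with F4 ([Ir(cod)Cl]2, chiral phosphoramidite, base) should give the branched (S)-aryl allyl ether F5, which fixes the future C2 in a form that cannot epimerise. Wittig methylenation (Ph3P=CH2) gives the bis-alkene F6, and ring-closing metathesis (second-generation Grubbs catalyst) closes the (S)-2-aryl-2H-chromene F7. Dihydroxylation (OsO4 cat., NMO) anti to the C2 aryl group should give the 2,3-trans-3,4-cis diol F8, and selective oxidation of the electron-rich benzylic C4 alcohol (DDQ) the (2R,3R)-bromo flavanonol F9. Suzuki–Miyaura coupling of F9 with boronate 10 (Pd(OAc)2/SPhos, K3PO4, THF/H2O, 40 °C) then gives 14.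

2. Step 17. What may go wrong: poor exo/endo or facial selectivity, slow cycloaddition with the bulky diene, or erosion of the ketol under the boron Lewis acid. The fallback reverses the order of events: the cycloaddition is run on a small robust diene and the heterocycle is built afterwards; it sets out from compounds 11 and 22 and comes back at compound 25. Diol 11 is silylated (TESCl, imidazole) to the bis-TES ether F10, which undergoes the same VANOL–borate Diels–Alder reaction with 22 to give the exo adduct F11 (a mixture at the ether carbon, which is harmless because that centre is equilibrated later). Selective cleavage of the two alkyl TES ethers (PPTS, MeOH, 0 °C) gives diol F12 and Dess–Martin oxidation gives dialdehyde F13. The carbene-catalysed benzoin closure of step 10 then gives ketol F14, ammonium acetate methanolysis gives F15, and TBAF/AcOH gives 25.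

3. Step 5. What may go wrong: base-induced aldol closure of the ester enolate onto the ortho aldehyde (benzofuran-type by-products) or silyl transfer to the phenoxide. The fallback replaces the SN2 step by a carbenoid O–H insertion under neutral conditions; it sets out from compound 5 and comes back at compound 7. Diazo transfer to 5 (p-acetamidobenzenesulfonyl azide, DBU, MeCN) gives methyl 2-{5-bromo-2-[(triisopropylsilyl)oxy]phenyl}-2-diazoacetate F16, and Rh2(OAc)4-catalysed O–H insertion into phenol 2 (CH2Cl2, rt) gives 7; step 4 is then not needed.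

**Further compounds**
F1 | step 10 | 5-bromo-2-[(triisopropylsilyl)oxy]benzaldehyde | O=Cc1cc(Br)ccc1O[Si](C(C)C)(C(C)C)C(C)C
F2 | step 10 | ethyl (2E)-3-{5-bromo-2-[(triisopropylsilyl)oxy]phenyl}prop-2-enoate | CCOC(=O)/C=C/c1cc(Br)ccc1O[Si](C(C)C)(C(C)C)C(C)C
F3 | step 10 | (2E)-3-{5-bromo-2-[(triisopropylsilyl)oxy]phenyl}prop-2-en-1-ol | OC/C=C/c1cc(Br)ccc1O[Si](C(C)C)(C(C)C)C(C)C
F4 | step 10 | (2E)-3-{5-bromo-2-[(triisopropylsilyl)oxy]phenyl}prop-2-en-1-yl methyl carbonate | COC(=O)OC/C=C/c1cc(Br)ccc1O[Si](C(C)C)(C(C)C)C(C)C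
F5 | step 10 | 2-{[(1S)-1-{5-bromo-2-[(triisopropylsilyl)oxy]phenyl}prop-2-en-1-yl]oxy}-4-[(triisopropylsilyl)oxy]benzaldehyde | Brc1ccc(O[Si](C(C)C)(C(C)C)C(C)C)c([C@H](C=C)Oc2cc(O[Si](C(C)C)(C(C)C)C(C)C)ccc2C=O)c1
F6 | step 10 | (S)-1-{5-bromo-2-[(triisopropylsilyl)oxy]phenyl}prop-2-en-1-yl 2-ethenyl-5-[(triisopropylsilyl)oxy]phenyl ether | Brc1ccc(O[Si](C(C)C)(C(C)C)C(C)C)c([C@H](C=C)Oc2cc(O[Si](C(C)C)(C(C)C)C(C)C)ccc2C=C)c1
F7 | step 10 | (2S)-2-{5-bromo-2-[(triisopropylsilyl)oxy]phenyl}-7-[(triisopropylsilyl)oxy]-2H-chromene | Brc1ccc(O[Si](C(C)C)(C(C)C)C(C)C)c([C@H]2Oc3cc(O[Si](C(C)C)(C(C)C)C(C)C)ccc3C=C2)c1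
F8 | step 10 | (2R,3S,4S)-2-{5-bromo-2-[(triisopropylsilyl)oxy]phenyl}-7-[(triisopropylsilyl)oxy]-3,4-dihydro-2H-chromene-3,4-diol | Brc1ccc(O[Si](C(C)C)(C(C)C)C(C)C)c([C@H]2Oc3cc(O[Si](C(C)C)(C(C)C)C(C)C)ccc3[C@H](O)[C@@H]2O)c1
F9 | step 10 | (2R,3R)-2-{5-bromo-2-[(triisopropylsilyl)oxy]phenyl}-3-hydroxy-7-[(triisopropylsilyl)oxy]-2,3-dihydro-4H-chromen-4-one | Brc1ccc(O[Si](C(C)C)(C(C)C)C(C)C)c([C@H]2Oc3cc(O[Si](C(C)C)(C(C)C)C(C)C)ccc3C(=O)[C@@H]2O)c1
F10 | step 17 | bis(triethylsilyl) ether of diol 11 (racemic) | CC(=C)/C=C/c1ccc(O[Si](C(C)C)(C(C)C)C(C)C)c(C(CO[Si](CC)(CC)CC)Oc2cc(O[Si](C(C)C)(C(C)C)C(C)C)ccc2CO[Si](CC)(CC)CC)c1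
F11 | step 17 | exo cycloadduct of F10 and 22 (mixture at the ether carbon) | CC1=C[C@@H](c2ccc(O[Si](C(C)C)(C(C)C)C(C)C)c(C(CO[Si](CC)(CC)CC)Oc3cc(O[Si](C(C)C)(C(C)C)C(C)C)ccc3CO[Si](CC)(CC)CC)c2)[C@H](C(=O)c2ccc3c(c2O)C=CC(C)(C)O3)[C@@H](c2ccc(OC(C)=O)cc2OC(C)=O)C1
F12 | step 17 | diol from F11 after cleavage of the two alkyl TES ethers | CC1=C[C@@H](c2ccc(O[Si](C(C)C)(C(C)C)C(C)C)c(C(CO)Oc3cc(O[Si](C(C)C)(C(C)C)C(C)C)ccc3CO)c2)[C@H](C(=O)c2ccc3c(c2O)C=CC(C)(C)O3)[C@@H](c2ccc(OC(C)=O)cc2OC(C)=O)C1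
F13 | step 17 | dialdehyde from F12 | CC1=C[C@@H](c2ccc(O[Si](C(C)C)(C(C)C)C(C)C)c(C(C=O)Oc3cc(O[Si](C(C)C)(C(C)C)C(C)C)ccc3C=O)c2)[C@H](C(=O)c2ccc3c(c2O)C=CC(C)(C)O3)[C@@H](c2ccc(OC(C)=O)cc2OC(C)=O)C1
F14 | step 17 | (2R,3R)-ketol adduct with free 3-OH (diacetate, two TIPS ethers) | CC1=C[C@@H](c2ccc(O[Si](C(C)C)(C(C)C)C(C)C)c([C@H]3Oc4cc(O[Si](C(C)C)(C(C)C)C(C)C)ccc4C(=O)[C@@H]3O)c2)[C@H](C(=O)c2ccc3c(c2O)C=CC(C)(C)O3)[C@@H](c2ccc(OC(C)=O)cc2OC(C)=O)C1
F15 | step 17 | deacetylated ketol adduct (two TIPS ethers) | CC1=C[C@@H](c2ccc(O[Si](C(C)C)(C(C)C)C(C)C)c([C@H]3Oc4cc(O[Si](C(C)C)(C(C)C)C(C)C)ccc4C(=O)[C@@H]3O)c2)[C@H](C(=O)c2ccc3c(c2O)C=CC(C)(C)O3)[C@@H](c2ccc(O)cc2O)C1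
F16 | step 5 | methyl 2-{5-bromo-2-[(triisopropylsilyl)oxy]phenyl}-2-diazoacetate | COC(=O)C(=[N+]=[N-])c1cc(Br)ccc1O[Si](C(C)C)(C(C)C)C(C)C
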